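The decalin is cut between ring A and ring B: C10 (quaternary, methyl) lies beta to the C6 oxygen and C9 sits para to C6, so ring B is a latent 2,6-dimethyl-1,4-benzoquinone, while C1–C4 with the C4 gem-dimethyl group is 4-methylpenta-1,3-diene. One catalytic enantioselective Diels–Alder reaction forms C1–C10 and C4–C5, sets the C10 quaternary centre and delivers the whole bicyclic core with both ring B oxygens in place. The enedione then guides hydride to C6, a vinyl addition/B-alkyl Suzuki sequence builds the Z side chain on C9, and an acid-mediated 1,3-hydroxyl shift creates C8=C9 and the 7α oxygen.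

Key step: step 1

Remark: labdane numbering is used throughout, and the target is read as (5S,6S,7S,10S,13Z)-7α,15-diacetoxylabda-8,13-dien-6β-ol (trans-decalin, 6β-OH free). The catalyst enantiomer in step 1 is the one that exposes the C2-Si face of the bound quinone. It is taken to be the (R)-prolinol-derived catalyst on the basis of the published selection rules; this assignment is not derived here, and the (S)-catalyst would be used if the sense proved opposite.

Step 1
Reactants: 1 2,6-dimethyl-1,4-benzoquinone; 2 4-methylpenta-1,3-diene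
Product: 3 (4aR,8aS)-2,5,5,8a-tetramethyl-4a,5,8,8a-tetrahydronaphthalene-1,4-dione (cis-fused adduct)
Conditions: (R)-3,3-diphenyl-1-(2-methylphenyl)tetrahydro-1H,3H-pyrrolo[1,2-c][1,3,2]oxazaborole (20 mol %) activated with AlBr3 (16 mol %), 2 (5 equiv), CH2Cl2, −78 → −40 °C, dark
Reagents that add atoms: none
Why: The AlBr3-activated oxazaborolidine binds the more basic, unhindered C4=O of 1 (future C6=O), which lowers the LUMO and puts its largest coefficient on the methyl-bearing C2 (future C10), and the diene adds with its most nucleophilic CH2 terminus leading in a concerted, asynchronous [4+2] cycloaddition. The closest known reaction types are the oxazaborolidinium-catalysed enantioselective Diels–Alder reaction of alkylquinones and the Lewis-acid-promoted cycloaddition of this same diene to cycloalkenones. Ring A is closed as a six-membered carbocycle by suprafacial [4+2] addition across the future C5–C10 bond, so the ring fusion is necessarily cis. C10 (S, quaternary) is fixed by the catalyst, which blocks one face of the bound enone so that the diene adds to the C2-Si face, while C5 (R) follows from the cis addition and is corrected in step 3. The step needs regioselectivity (CH2 to C10, CMe2 to C5), which the matched polarisation and the avoidance of a bond between two fully substituted carbons secure, and periselectivity for [4+2] over stepwise [2+2] or ene paths, which excess diene and low temperature favour; the two enone C=C bonds of 1 are homotopic, and the trisubstituted enedione of 3 should not add a second diene.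

Step 2
Reactants: 3 cis-fused Diels–Alder adduct
Product: 4 (4aR,8aS)-2,5,5,8a-tetramethyl-4a,5,6,7,8,8a-hexahydronaphthalene-1,4-dione (cis-fused)
Conditions: H2 (1 atm), RhCl(PPh3)3 (5 mol %), benzene–EtOH, rt
Reagents that add atoms: none
Why: Homogeneous hydrogenation with Wilkinson's catalyst discriminates by substitution, so the cis-disubstituted C2=C3 bond should be reduced while the trisubstituted, doubly conjugated C7=C8 enedione bond is spared; no stereocentre is formed.

Step 3
Reactants: 4 cis-fused enedione
Product: 5 (4aS,8aS)-2,5,5,8a-tetramethyl-4a,5,6,7,8,8a-hexahydronaphthalene-1,4-dione (trans-fused)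
Conditions: DBU (0.2 equiv), CH2Cl2, rt
Reagents that add atoms: none
Why: Base-mediated epimerisation through the C5=C6 enolate under thermodynamic control should set C5 (S, 5α-H), because quaternary C10 cannot invert or aromatise and the trans-fused 4,4,10-trimethyl decalin, the arrangement of the natural 6-oxo labdanes, is expected to be the more stable.

Step 4
Reactants: 5 trans-fused enedione
Product: 6 (4R,4aS,8aS)-4-hydroxy-2,5,5,8a-tetramethyl-4a,5,6,7,8,8a-hexahydronaphthalen-1(4H)-one (6β-hydroxy enone)
Conditions: NaBH4 (1.0 equiv), CeCl3·7H2O (1.0 equiv), MeOH, −78 °C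
Reagents that add atoms: none
Why: Luche 1,2-reduction should occur at the less hindered C6 carbonyl (C9 is flanked by quaternary C10 and the C8 methyl) from the α face, opposite the axial C10 and C4β methyl groups, giving the axial 6β-alcohol by substrate control.

Step 5
Reactants: 6 6β-hydroxy enone
Product: 7 (1S,4R,4aS,8aS)-1-ethenyl-2,5,5,8a-tetramethyl-1,4,4a,5,6,7,8,8a-octahydronaphthalene-1,4-diol
Conditions: vinylmagnesium bromide (3.5 equiv), CeCl3 (3.5 equiv), THF, −78 → 0 °C; aq. NH4Cl
Reagents that add atoms: vinylmagnesium bromide, C=C[Mg]Br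
Why: Organocerium-type 1,2-addition (Imamoto conditions) to the non-enolisable C9 enone carbonyl after deprotonation of the 6-OH should proceed anti to the angular methyl to give the 9β-alcohol, whose configuration is immaterial because C9 becomes trigonal again in step 8.

Step 6
Reactants: 8 but-2-yn-1-ol
Product: 10 (Z)-3-iodobut-2-en-1-ol, via sodium alkenylalanate 9 (not isolated)
Conditions: NaAlH2(OCH2CH2OMe)2 (Red-Al, 1.5 equiv), Et2O, 0 °C → rt; then I2, THF, −78 °C
Reagents that add atoms: iodine, II
Why: Alkoxide-directed trans-hydroalumination places aluminium on C3 cis to the CH2O group in a five-membered alanate, and iodo-dealumination with retention gives the Z-vinyl iodide that defines the 13Z geometry.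

Step 7
Reactants: 7 vinyl carbinol; 10 (Z)-3-iodobut-2-en-1-ol
Product: 12 (5S,6R,9S,10S,13Z)-labda-7,13-diene-6,9,15-triol, via B-alkyl-9-BBN adduct 11 (not isolated)
Conditions: 9-BBN dimer (3 equiv B–H), THF, rt; then 10 (1.5 equiv), PdCl2(dppf) (5 mol %), AsPh3, Cs2CO3, DMF–H2O, rt → 50 °C
Reagents that add atoms: none
Why: Anti-Markovnikov hydroboration of the only monosubstituted alkene followed by B-alkyl Suzuki–Miyaura coupling should form C12–C13 with retention of the vinyl iodide geometry; no new stereocentre is formed.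

Step 8
Reactants: 12 labda-7,13-diene-6β,9,15-triol
Product: 13 (5S,6S,7S,10S,13Z)-labda-8,13-diene-6,7,15-triol (6β,7α-diol)
Conditions: HClO4 (0.05 M), THF–H2O (3:1), 0 °C → rt, stopped at full conversion of 12
Reagents that add atoms: water, O
Why: In this acid-catalysed 1,3-hydroxyl (oxotropic allylic) transposition the crowded tertiary allylic 9-OH ionises to the C7–C8–C9 allyl cation, which water should capture at C7 to give the tetrasubstituted C8=C9 alkene, attacking axially on the α face anti to the axial 6β-OH (directly or through a transient 6β,7β-epoxide) and so setting C7 (S, 7α-OH, trans-diaxial to 6β-OH).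

Step 9
Reactants: 13 labda-8,13-diene-6β,7α,15-triol
Product: 14 (5S,6S,7S,10S,13Z)-7,15-diacetoxylabda-8,13-dien-6-ol (target)
Conditions: Ac2O (3 equiv), pyridine, DMAP (5 mol %), CH2Cl2, 0 °C → rt
Reagents that add atoms: acetic anhydride, CC(=O)OC(C)=O
Why: DMAP-catalysed acylation should take the primary C15 and the allylic 7α hydroxyls, while the axial 6β-OH, flanked by the syn-axial C4β and C10 methyl groups, stays free and the trans-diaxial diol geometry excludes acyl migration.

Compound list
1 | 2,6-dimethyl-1,4-benzoquinone | CC1=CC(=O)C=C(C)C1=O | starting material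
2 | 4-methylpenta-1,3-diene | C=CC=C(C)C | starting material
3 | (4aR,8aS)-2,5,5,8a-tetramethyl-4a,5,8,8a-tetrahydronaphthalene-1,4-dione | O=C1C(C)=CC(=O)[C@@H]2C(C)(C)C=CC[C@]12C | intermediate
4 | (4aR,8aS)-2,5,5,8a-tetramethyl-4a,5,6,7,8,8a-hexahydronaphthalene-1,4-dione | O=C1C(C)=CC(=O)[C@@H]2C(C)(C)CCC[C@]12C | intermediate
5 | (4aS,8aS)-2,5,5,8a-tetramethyl-4a,5,6,7,8,8a-hexahydronaphthalene-1,4-dione | O=C1C(C)=CC(=O)[C@H]2C(C)(C)CCC[C@]12C | intermediate
6 | (4R,4aS,8aS)-4-hydroxy-2,5,5,8a-tetramethyl-4a,5,6,7,8,8a-hexahydronaphthalen-1(4H)-one | O=C1C(C)=C[C@@H](O)[C@H]2C(C)(C)CCC[C@]12C | intermediate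
7 | (1S,4R,4aS,8aS)-1-ethenyl-2,5,5,8a-tetramethyl-1,4,4a,5,6,7,8,8a-octahydronaphthalene-1,4-diol | C=C[C@]1(O)C(C)=C[C@@H](O)[C@H]2C(C)(C)CCC[C@]12C | intermediate
8 | but-2-yn-1-ol | CC#CCO | starting material
9 | sodium cyclic (Z)-alkenylalanate from 8 and Red-Al (Al on C3, O–Al chelate, two 2-methoxyethoxy ligands) | CC1=CCO[Al-]1(OCCOC)OCCOC.[Na+] | intermediate
10 | (Z)-3-iodobut-2-en-1-ol | OC/C=C(/C)I | intermediate
11 | 9-[2-((1S,4R,4aS,8aS)-1,4-dihydroxy-2,5,5,8a-tetramethyl-1,4,4a,5,6,7,8,8a-octahydronaphthalen-1-yl)ethyl]-9-borabicyclo[3.3.1]nonane | B1(CC[C@]3(O)C(C)=C[C@@H](O)[C@H]4C(C)(C)CCC[C@]34C)C2CCCC1CCC2 | intermediate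
12 | (5S,6R,9S,10S,13Z)-labda-7,13-diene-6,9,15-triol | OC/C=C(/C)CC[C@]1(O)C(C)=C[C@@H](O)[C@H]2C(C)(C)CCC[C@]12C | intermediate
13 | (5S,6S,7S,10S,13Z)-labda-8,13-diene-6,7,15-triol | OC/C=C(/C)CCC1=C(C)[C@H](O)[C@@H](O)[C@H]2C(C)(C)CCC[C@]12C | intermediate
14 | (5S,6S,7S,10S,13Z)-7,15-diacetoxylabda-8,13-dien-6-ol | CC(=O)OC/C=C(/C)CCC1=C(C)[C@H](OC(C)=O)[C@@H](O)[C@H]2C(C)(C)CCC[C@]12C | target

Total step count: 9. Longest linear sequence: 8 steps (steps 1–5, 7, 8, 9); step 6 is a one-step side branch.

Steps most likely to fail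

Step 1. The diene must reach an s-cis conformation against its Z-methyl group, so cycloaddition may be too slow and the diene may instead be consumed by cationic oligomerisation or by stepwise [2+2] or ene addition. Facial discrimination may also erode at the higher temperature then needed. The fallback sets out from 1 and comes back at 3, replacing the diene by its 2-silyloxy analogue, which is far more nucleophilic and can also close ring A stepwise (Mukaiyama–Michael addition, then ring closure). Commercial mesityl oxide with TBSOTf/Et3N should give 2-(tert-butyldimethylsilyloxy)-4-methylpenta-1,3-diene F1. Cycloaddition of F1 with 1 under the same chiral oxazaborolidinium catalysis, for which 2-silyloxydienes are the standard diene class, should give (4aR,8aS)-7-(tert-butyldimethylsilyloxy)-2,5,5,8a-tetramethyl-4a,5,8,8a-tetrahydronaphthalene-1,4-dione F2. CsF/PhNTf2 in DME should convert the silyl enol ether into (4aR,8aS)-2,5,5,8a-tetramethyl-1,4-dioxo-4a,5,8,8a-tetrahydronaphthalen-7-yl trifluoromethanesulfonate F3, and Pd(PPh3)4/LiCl/Bu3SnH in THF should reduce the C–OTf bond to C–H, giving 3.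

Step 8. Capture of the allyl cation at C7 may be accompanied by proton loss to dienes, by closure of the cis-related 6β-OH onto C9, by attack on the β face, or by ionisation of the Z-allylic alcohol of the side chain. The fallback sets out from 12 and comes back at 13, fixing C7 by an oxidative transposition and a hydroxyl-directed reduction. TBSOTf/2,6-lutidine should silylate the C15 and 6β hydroxyls (the tertiary 9-OH is left) to give (5S,6R,9S,10S,13Z)-6,15-bis(tert-butyldimethylsilyloxy)labda-7,13-dien-9-ol F6. Pyridinium chlorochromate (C5H5NH[CrO3Cl]) in CH2Cl2 (Dauben–Babler oxidative 1,3-transposition) should give (5S,6S,10S,13Z)-6,15-bis(tert-butyldimethylsilyloxy)labda-8,13-dien-7-one F7. HF·pyridine should give (5S,6S,10S,13Z)-6,15-dihydroxylabda-8,13-dien-7-one F8. Me4NBH(OAc)3 in MeCN–AcOH at −20 °C should then deliver hydride intramolecularly from the 6β-oxygen to the β face of C7, giving the 6β,7α-diol 13.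

Step 2. The enedione C7=C8 bond may be hydrogenated competitively, or the C2=C3 bond next to quaternary C4 may react too slowly. The fallback sets out from 3 and comes back at 5, giving up chemoselectivity and restoring the enedione afterwards. H2 over 10% Pd/C in EtOAc should reduce both C=C bonds to (4aR,8aS)-2,5,5,8a-tetramethyloctahydronaphthalene-1,4-dione F4 (C2 epimers). K2CO3/MeOH should equilibrate C5 and C8 to (2R,4aS,8aS)-2,5,5,8a-tetramethyloctahydronaphthalene-1,4-dione F5 (trans-fused, equatorial methyl). SeO2 in refluxing t-BuOH, the classical dehydrogenation of 1,4-diketones, can only introduce the C7=C8 bond and should give 5.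

Further compounds
F1 | step 1 | 2-(tert-butyldimethylsilyloxy)-4-methylpenta-1,3-diene | C=C(O[Si](C)(C)C(C)(C)C)C=C(C)C
F2 | step 1 | (4aR,8aS)-7-(tert-butyldimethylsilyloxy)-2,5,5,8a-tetramethyl-4a,5,8,8a-tetrahydronaphthalene-1,4-dione | O=C1C(C)=CC(=O)[C@@H]2C(C)(C)C=C(O[Si](C)(C)C(C)(C)C)C[C@]12C
F3 | step 1 | (4aR,8aS)-2,5,5,8a-tetramethyl-1,4-dioxo-4a,5,8,8a-tetrahydronaphthalen-7-yl trifluoromethanesulfonate | O=C1C(C)=CC(=O)[C@@H]2C(C)(C)C=C(OS(=O)(=O)C(F)(F)F)C[C@]12C
F4 | step 2 | (4aR,8aS)-2,5,5,8a-tetramethyloctahydronaphthalene-1,4-dione (C2 epimers) | O=C1C(C)CC(=O)[C@@H]2C(C)(C)CCC[C@]12C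
F5 | step 2 | (2R,4aS,8aS)-2,5,5,8a-tetramethyloctahydronaphthalene-1,4-dione | O=C1[C@H](C)CC(=O)[C@H]2C(C)(C)CCC[C@]12C
F6 | step 8 | (5S,6R,9S,10S,13Z)-6,15-bis(tert-butyldimethylsilyloxy)labda-7,13-dien-9-ol | CC(C)(C)[Si](C)(C)OC/C=C(/C)CC[C@]1(O)C(C)=C[C@@H](O[Si](C)(C)C(C)(C)C)[C@H]2C(C)(C)CCC[C@]12C
F7 | step 8 | (5S,6S,10S,13Z)-6,15-bis(tert-butyldimethylsilyloxy)labda-8,13-dien-7-one | CC(C)(C)[Si](C)(C)OC/C=C(/C)CCC1=C(C)C(=O)[C@@H](O[Si](C)(C)C(C)(C)C)[C@H]2C(C)(C)CCC[C@]12C
F8 | step 8 | (5S,6S,10S,13Z)-6,15-dihydroxylabda-8,13-dien-7-one | OC/C=C(/C)CCC1=C(C)C(=O)[C@@H](O)[C@H]2C(C)(C)CCC[C@]12C
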